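**Plan**

- Retrosynthesis: after unmasking (aryl silyl ether, dioxolane, two methyl enol ethers) the benzene ring is cut at the C(OH)–C(acetyl) bond and at the bond between the second oxygenated carbon and the CH2-bearing carbon. This gives a 3-methoxycyclobutenone that already carries the CH2-linked, enol-protected acetylfilicinic ring, and a siloxyalkyne with a ketal-masked acetyl group.
- The cyclobutenone is cut across its ring (C1–C4 and C2–C3) into an alkylketene and 1,1-dimethoxyethene. The ketene chain goes back to the ring–CH2 bond made by Michael addition of acetylfilicinic acid to an acrylate, and the filicinic ring to geminal dimethylation of 2,4,6-trihydroxyacetophenone.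
- Forward order of rings: dearomatised six-membered ring (step 1), four-membered ring (step 5), benzene ring (step 8). The siloxyalkyne is made separately in two steps and joined in step 8.
- Enabling feature: the benzene ring is pentasubstituted with oxygen on alternate carbons. Its contiguous CH2-bearing carbon, C(OMe), CH and C(OH) map onto the four carbons of a 2-substituted 3-methoxycyclobutenone; the acetyl-bearing carbon and the other C(OH) map onto the two carbons of a siloxyalkyne.
- Stereochemistry: the target has no stereocentre. The only selectivity to secure is the regiochemistry of the annulation, which the polarity of the siloxyalkyne sets.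

Key step: step 8

Assumption: diazoalkane methylation of the filicinic dienol (step 3) is taken to give the cross-conjugated 3,5-dimethoxycyclohexa-2,5-dienone isomer; any O-methyl regioisomer formed alongside would be carried through and converges on the same trione in step 9. Enolised triones are drawn in the tautomer used for the target.

**Route**

Step 1
Reactants: 1 2,4,6-trihydroxyacetophenone
Product: 2 acetylfilicinic acid (2-acetyl-3,5-dihydroxy-4,4-dimethylcyclohexa-2,5-dien-1-one)
Conditions: MeI (2.2 equiv), NaOMe (3.5 equiv), MeOH, 0 °C to rt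
Reagents that add atoms: iodomethane, CI
Why: Dearomative geminal C-methylation of the acylphloroglucinol polyanion is a standard entry to acylfilicinic acids, the second methyl group entering at the carbon already methylated because that step turns the ring into a stable vinylogous acid.

Step 2
Reactants: 2 acetylfilicinic acid; 3 allyl acrylate
Product: 4 allyl 3-(5-acetyl-2,4-dihydroxy-3,3-dimethyl-6-oxocyclohexa-1,4-dien-1-yl)propanoate
Conditions: Et3N (1.2 equiv), MeCN, 60 °C
Reagents that add atoms: none
Why: Michael addition of the vinylogous-acid enolate of 2 through its only unsubstituted ring carbon to the acrylate is the C-alkylation that cyclic 1,3-diones undergo with acrylic esters, and a tertiary amine avoids the transesterification an alkoxide would cause.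

Step 3
Reactants: 4 allyl 3-(5-acetyl-2,4-dihydroxy-3,3-dimethyl-6-oxocyclohexa-1,4-dien-1-yl)propanoate
Product: 5 allyl 3-(5-acetyl-2,4-dimethoxy-3,3-dimethyl-6-oxocyclohexa-1,4-dien-1-yl)propanoate
Conditions: Me3SiCHN2 (3 equiv), MeOH/toluene 1:4, 0 °C to rt
Reagents that add atoms: (trimethylsilyl)diazomethane, C[Si](C)(C)C=[N+]=[N-]
Why: Diazoalkane O-methylation acts only on the two acidic enol hydroxyls (no C-alkylation, ester untouched) and turns the trione into neutral vinylogous esters that can neither protonate a siloxyalkyne nor add to a ketene later on.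

Step 4
Reactants: 5 allyl 3-(5-acetyl-2,4-dimethoxy-3,3-dimethyl-6-oxocyclohexa-1,4-dien-1-yl)propanoate
Product: 6 3-(5-acetyl-2,4-dimethoxy-3,3-dimethyl-6-oxocyclohexa-1,4-dien-1-yl)propanoic acid
Conditions: Pd(PPh3)4 (5 mol %), N-methylaniline (2 equiv), THF, rt
Reagents that add atoms: none
Why: Tsuji–Trost deallylation with zerovalent palladium and a weakly basic amine as allyl acceptor frees the carboxylic acid under neutral conditions that neither hydrolyse nor aminolyse the vinylogous methyl esters.

Step 5
Reactants: 6 3-(5-acetyl-2,4-dimethoxy-3,3-dimethyl-6-oxocyclohexa-1,4-dien-1-yl)propanoic acid; 7 1,1-dimethoxyethene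
Product: 11 2-[(5-acetyl-2,4-dimethoxy-3,3-dimethyl-6-oxocyclohexa-1,4-dien-1-yl)methyl]-3-methoxycyclobut-2-en-1-one, via acid chloride 8 (not isolated), via alkylketene 9 (not isolated), via dimethoxycyclobutanone 10 (not isolated)
Conditions: 1-chloro-N,N,2-trimethylprop-1-en-1-amine (1.05 equiv), CH2Cl2, 0 °C to rt; then slow addition to 7 (5 equiv) and Et3N (1.5 equiv), CH2Cl2, 40 °C; SiO2 to complete loss of MeOH
Reagents that add atoms: none
Why: Neutral chlorination with the α-chloroenamine gives 8, dehydrochlorination by Et3N releases aldoketene 9, whose carbonyl carbon is attacked by the CH2 terminus of the ketene acetal in a ketene–ketene acetal [2+2] cycloaddition so that the acetal carbon ends next to the substituted carbon, and loss of methanol from racemic 10 towards that carbon gives the conjugated vinylogous ester 11.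

Step 6
Reactants: 12 ethyl pyruvate
Product: 13 ethyl 2-methyl-1,3-dioxolane-2-carboxylate
Conditions: HOCH2CH2OH, TsOH·H2O (cat.), toluene, reflux, azeotropic removal of water
Reagents that add atoms: ethylene glycol, OCCO
Why: Acid-catalysed ketalisation of the ketone carbonyl of an α-keto ester with a 1,2-diol under water removal is routine and leaves the ester for the homologation.

Step 7
Reactants: 13 ethyl 2-methyl-1,3-dioxolane-2-carboxylate
Product: 16 triisopropyl{[(2-methyl-1,3-dioxolan-2-yl)ethynyl]oxy}silane, via lithium dibromoenolate 14 (not isolated), via lithium ynolate 15 (not isolated)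
Conditions: CH2Br2, lithium 2,2,6,6-tetramethylpiperidide, THF, −78 °C; LiN(SiMe3)2; n-BuLi, −78 °C to rt; i-Pr3SiCl, −78 to 0 °C; non-acidic work-up
Reagents that add atoms: dibromomethane, BrCBr; chlorotriisopropylsilane, CC(C)[Si](Cl)(C(C)C)C(C)C
Why: Kowalski ester homologation stopped at the ynolate: addition of LiCHBr2 to the ester, enolisation to 14, bromine–lithium exchange and 1,2-shift of the dioxolanyl carbon give 15, which the bulky silyl chloride captures on oxygen as a thermally robust siloxyalkyne.

Step 8
Reactants: 11 2-[(5-acetyl-2,4-dimethoxy-3,3-dimethyl-6-oxocyclohexa-1,4-dien-1-yl)methyl]-3-methoxycyclobut-2-en-1-one; 16 triisopropyl{[(2-methyl-1,3-dioxolan-2-yl)ethynyl]oxy}silane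
Product: 21 2-acetyl-6-{[4-hydroxy-6-methoxy-3-(2-methyl-1,3-dioxolan-2-yl)-2-(triisopropylsilyloxy)phenyl]methyl}-3,5-dimethoxy-4,4-dimethylcyclohexa-2,5-dien-1-one, via vinylketene 17 (not isolated), via vinylcyclobutenone 18 (not isolated), via dienylketene 19 (not isolated), via cyclohexadienone 20 (not isolated)
Conditions: 16 (1.5 equiv), degassed toluene, 110 °C, sealed tube, exclusion of light
Reagents that add atoms: none
Why: Danheiser benzannulation: thermal 4π electrocyclic opening of 11 breaks its C1–C4 bond to give vinylketene 17, whose ketene C=C adds the siloxyalkyne in a regioselective [2+2] cycloaddition to 4-vinylcyclobutenone 18. A second 4π opening gives dienylketene 19, and thermal disrotatory 6π electrocyclisation bonds the ketene carbon to the terminal CH2 (the former C4 of 11) to close the six-membered ring as dienone 20, which tautomerises to phenol 21. The closest known reaction type is the annulation of cyclobutenones with triisopropylsiloxyalkynes to resorcinol monosilyl ethers, here with a 3-alkoxycyclobutenone as the four-carbon partner. No stereocentre remains (the quaternary carbon of racemic 18 becomes sp2); the selectivity needed is the orientation of the [2+2] step, which the polarisation of the siloxyalkyne secures because its carbon remote from oxygen attacks the ketene carbonyl carbon, placing the dioxolanyl carbon next to the new hydroxyl carbon and the silyloxy carbon next to the bridge-bearing carbon. The filicinic unit travels as a neutral bis(enol ether) that cannot add to the ketenes or protonate the alkyne, heat is used instead of light because the cross-conjugated dienone would rearrange on irradiation, and the excess of 16 keeps the vinylketene concentration low and limits O-acylation of the phenol formed.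

Step 9
Reactants: 21 2-acetyl-6-{[4-hydroxy-6-methoxy-3-(2-methyl-1,3-dioxolan-2-yl)-2-(triisopropylsilyloxy)phenyl]methyl}-3,5-dimethoxy-4,4-dimethylcyclohexa-2,5-dien-1-one
Product: 23 2-acetyl-6-[(3-acetyl-2,4-dihydroxy-6-methoxyphenyl)methyl]-3,5-dihydroxy-4,4-dimethylcyclohexa-2,5-dien-1-one, via desilylated resorcinol 22 (not isolated)
Conditions: Bu4NF (1.1 equiv), THF, 0 °C; then 3 M aq HCl, 50 °C
Reagents that add atoms: water, O
Why: Fluoride desilylation removes the aryl silyl ether while the trione is still masked (so no base-induced exchange at the methylene bridge can occur), and dilute aqueous acid then effects acetal hydrolysis of the dioxolane to the aryl methyl ketone and vinylogous-ester hydrolysis of both methyl enol ethers by addition–elimination of water, the aryl methyl ether being inert.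

**Compound list**

1 | 2,4,6-trihydroxyacetophenone | CC(=O)c1c(O)cc(O)cc1O | starting material
2 | acetylfilicinic acid, 2-acetyl-3,5-dihydroxy-4,4-dimethylcyclohexa-2,5-dien-1-one | CC(=O)C1=C(O)C(C)(C)C(O)=CC1=O | intermediate
3 | allyl acrylate (prop-2-en-1-yl prop-2-enoate) | C=CC(=O)OCC=C | starting material
4 | allyl 3-(5-acetyl-2,4-dihydroxy-3,3-dimethyl-6-oxocyclohexa-1,4-dien-1-yl)propanoate | C=CCOC(=O)CCC1=C(O)C(C)(C)C(O)=C(C(C)=O)C1=O | intermediate
5 | allyl 3-(5-acetyl-2,4-dimethoxy-3,3-dimethyl-6-oxocyclohexa-1,4-dien-1-yl)propanoate | C=CCOC(=O)CCC1=C(OC)C(C)(C)C(OC)=C(C(C)=O)C1=O | intermediate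
6 | 3-(5-acetyl-2,4-dimethoxy-3,3-dimethyl-6-oxocyclohexa-1,4-dien-1-yl)propanoic acid | OC(=O)CCC1=C(OC)C(C)(C)C(OC)=C(C(C)=O)C1=O | intermediate
7 | 1,1-dimethoxyethene | C=C(OC)OC | starting material
8 | 3-(5-acetyl-2,4-dimethoxy-3,3-dimethyl-6-oxocyclohexa-1,4-dien-1-yl)propanoyl chloride | ClC(=O)CCC1=C(OC)C(C)(C)C(OC)=C(C(C)=O)C1=O | intermediate
9 | 3-(5-acetyl-2,4-dimethoxy-3,3-dimethyl-6-oxocyclohexa-1,4-dien-1-yl)prop-1-en-1-one (alkylketene) | O=C=CCC1=C(OC)C(C)(C)C(OC)=C(C(C)=O)C1=O | intermediate
10 | 2-[(5-acetyl-2,4-dimethoxy-3,3-dimethyl-6-oxocyclohexa-1,4-dien-1-yl)methyl]-3,3-dimethoxycyclobutan-1-one (racemic) | O=C1CC(OC)(OC)C1CC2=C(OC)C(C)(C)C(OC)=C(C(C)=O)C2=O | intermediate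
11 | 2-[(5-acetyl-2,4-dimethoxy-3,3-dimethyl-6-oxocyclohexa-1,4-dien-1-yl)methyl]-3-methoxycyclobut-2-en-1-one | O=C1CC(OC)=C1CC2=C(OC)C(C)(C)C(OC)=C(C(C)=O)C2=O | intermediate
12 | ethyl pyruvate | CCOC(=O)C(C)=O | starting material
13 | ethyl 2-methyl-1,3-dioxolane-2-carboxylate | CCOC(=O)C1(C)OCCO1 | intermediate
14 | lithium 2,2-dibromo-1-(2-methyl-1,3-dioxolan-2-yl)ethen-1-olate | [Li+].[O-]C(=C(Br)Br)C1(C)OCCO1 | intermediate
15 | lithium 2-(2-methyl-1,3-dioxolan-2-yl)ethyn-1-olate | [Li+].[O-]C#CC1(C)OCCO1 | intermediate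
16 | triisopropyl{[(2-methyl-1,3-dioxolan-2-yl)ethynyl]oxy}silane | CC1(C#CO[Si](C(C)C)(C(C)C)C(C)C)OCCO1 | intermediate
17 | 2-[(5-acetyl-2,4-dimethoxy-3,3-dimethyl-6-oxocyclohexa-1,4-dien-1-yl)methyl]-3-methoxybuta-1,3-dien-1-one (vinylketene) | O=C=C(CC1=C(OC)C(C)(C)C(OC)=C(C(C)=O)C1=O)C(OC)=C | intermediate
18 | 4-[(5-acetyl-2,4-dimethoxy-3,3-dimethyl-6-oxocyclohexa-1,4-dien-1-yl)methyl]-4-(1-methoxyethenyl)-2-(2-methyl-1,3-dioxolan-2-yl)-3-(triisopropylsilyloxy)cyclobut-2-en-1-one (racemic) | O=C1C(C2(C)OCCO2)=C(O[Si](C(C)C)(C(C)C)C(C)C)C1(CC3=C(OC)C(C)(C)C(OC)=C(C(C)=O)C3=O)C(OC)=C | intermediate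
19 | (3E)-4-[(5-acetyl-2,4-dimethoxy-3,3-dimethyl-6-oxocyclohexa-1,4-dien-1-yl)methyl]-5-methoxy-2-(2-methyl-1,3-dioxolan-2-yl)-3-(triisopropylsilyloxy)hexa-1,3,5-trien-1-one (dienylketene) | O=C=C(C1(C)OCCO1)/C(O[Si](C(C)C)(C(C)C)C(C)C)=C(/CC2=C(OC)C(C)(C)C(OC)=C(C(C)=O)C2=O)C(OC)=C | intermediate
20 | 4-[(5-acetyl-2,4-dimethoxy-3,3-dimethyl-6-oxocyclohexa-1,4-dien-1-yl)methyl]-5-methoxy-2-(2-methyl-1,3-dioxolan-2-yl)-3-(triisopropylsilyloxy)cyclohexa-2,4-dien-1-one | O=C1CC(OC)=C(CC2=C(OC)C(C)(C)C(OC)=C(C(C)=O)C2=O)C(O[Si](C(C)C)(C(C)C)C(C)C)=C1C3(C)OCCO3 | intermediate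
21 | 2-acetyl-6-{[4-hydroxy-6-methoxy-3-(2-methyl-1,3-dioxolan-2-yl)-2-(triisopropylsilyloxy)phenyl]methyl}-3,5-dimethoxy-4,4-dimethylcyclohexa-2,5-dien-1-one | COc1cc(O)c(C2(C)OCCO2)c(O[Si](C(C)C)(C(C)C)C(C)C)c1CC3=C(OC)C(C)(C)C(OC)=C(C(C)=O)C3=O | intermediate
22 | 2-acetyl-6-{[2,4-dihydroxy-6-methoxy-3-(2-methyl-1,3-dioxolan-2-yl)phenyl]methyl}-3,5-dimethoxy-4,4-dimethylcyclohexa-2,5-dien-1-one | COc1cc(O)c(C2(C)OCCO2)c(O)c1CC3=C(OC)C(C)(C)C(OC)=C(C(C)=O)C3=O | intermediate
23 | 2-acetyl-6-[(3-acetyl-2,4-dihydroxy-6-methoxyphenyl)methyl]-3,5-dihydroxy-4,4-dimethylcyclohexa-2,5-dien-1-one (CNP0224819.0) | COc1cc(O)c(C(C)=O)c(O)c1CC2=C(O)C(C)(C)C(O)=C(C(C)=O)C2=O | target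

**Step count and risks**

Total: 9 steps. Longest linear sequence: 7 steps (steps 1, 2, 3, 4, 5, 8, 9); steps 6 and 7 form the two-step branch to the siloxyalkyne.

Steps most likely to fail:

1. Step 8. The vinylogous-ester conjugation of the 3-methoxycyclobutenone may make its 4π opening slower than thermal decay of the siloxyalkyne or acid-triggered ionisation of its propargylic ketal. The phenol formed may also be O-acylated by remaining vinylketene. Fallback: the arene is taken ready-made and the bridge bond is formed instead. Setting out from 2, commercial 1-(2,6-dihydroxy-4-methoxyphenyl)ethan-1-one F1 would be aminomethylated (aqueous CH2O, Me2NH, EtOH) to the Mannich base 1-{3-[(dimethylamino)methyl]-2,6-dihydroxy-4-methoxyphenyl}ethan-1-one F2. Heating F2 with 2 in dioxane should expel dimethylamine to an ortho-quinone methide that is captured by the free ring carbon of 2, rejoining the route at 23.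

2. Step 5. C-acylation of the ketene acetal by the acid chloride, or dimerisation of the aldoketene, may outrun the [2+2] cycloaddition. Loss of methanol in the other direction is the lesser concern, since that double-bond isomer would lead to the same resorcinol after desilylation. Fallback: the four-membered ring is brought in ready-made, which bypasses steps 2 to 5.
   - Setting out from 2, a Mannich reaction (aqueous CH2O, Me2NH) should give 2-acetyl-6-[(dimethylamino)methyl]-3,5-dihydroxy-4,4-dimethylcyclohexa-2,5-dien-1-one F3.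
   - Commercial 3-ethoxycyclobut-2-en-1-one F4 would be hydrolysed with dilute aqueous HCl to cyclobutane-1,3-dione F5, used at once.
   - Warming F3 with F5 in dioxane should give, by amine loss and Michael addition of the dione C2 to the enone methide, 2-[(5-acetyl-2,4-dihydroxy-3,3-dimethyl-6-oxocyclohexa-1,4-dien-1-yl)methyl]-3-hydroxycyclobut-2-en-1-one F6.
   - Exhaustive O-methylation of F6 with Me3SiCHN2 rejoins the route at 11.

3. Step 2. The strongly delocalised enolate of 2 may add too slowly to a simple acrylate, so that acrylate oligomerisation or reversible O-addition dominates. Fallback: acylation first, then C–C bond formation. Setting out from 2, acryloyl chloride and Et3N in warm toluene should give, by O-acylation and intramolecular conjugate addition, the enol lactone 6-acetyl-7-hydroxy-8,8-dimethyl-3,4-dihydro-2H-chromene-2,5(8H)-dione F7. Alcoholysis of F7 with allyl alcohol and DMAP opens the activated enol ester and rejoins the route at 4.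

**Further compounds**

F1 | step 8 | 1-(2,6-dihydroxy-4-methoxyphenyl)ethan-1-one | COc1cc(O)c(C(C)=O)c(O)c1
F2 | step 8 | 1-{3-[(dimethylamino)methyl]-2,6-dihydroxy-4-methoxyphenyl}ethan-1-one | COc1cc(O)c(C(C)=O)c(O)c1CN(C)C
F3 | step 5 | 2-acetyl-6-[(dimethylamino)methyl]-3,5-dihydroxy-4,4-dimethylcyclohexa-2,5-dien-1-one | CN(C)CC1=C(O)C(C)(C)C(O)=C(C(C)=O)C1=O
F4 | step 5 | 3-ethoxycyclobut-2-en-1-one | CCOC1=CC(=O)C1
F5 | step 5 | cyclobutane-1,3-dione | O=C1CC(=O)C1
F6 | step 5 | 2-[(5-acetyl-2,4-dihydroxy-3,3-dimethyl-6-oxocyclohexa-1,4-dien-1-yl)methyl]-3-hydroxycyclobut-2-en-1-one | O=C1CC(O)=C1CC2=C(O)C(C)(C)C(O)=C(C(C)=O)C2=O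
F7 | step 2 | 6-acetyl-7-hydroxy-8,8-dimethyl-3,4-dihydro-2H-chromene-2,5(8H)-dione | CC(=O)C1=C(O)C(C)(C)C2=C(CCC(=O)O2)C1=O
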